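Decide to follow the wear on the enzyme, not E.

    E + Q ⇌ E.Q (K1 = 900 /M, k1 = 23000 /M/s)
    E.Q ⇌ Q + L (K2 = 0.80 M, k2 = 6.7 /s)
    Q + Z → Q.Z (k3 = 2600 /M/s)

| flask | E | Q | Z | remark | time |
|---|---|---|---|---|---|
| north-east | 0.050 M | 38 µM | 36 µM | a single well-mixed tank run continuously and read at steady state, 2.0 min in it on average |  |
| east | 0.050 M | 38 µM | 36 µM | a closed flask charged with all of it at once and left for 2.0 min | 2.0 min |
| south | 0.050 M (fed, over 1.60 min) | 38 µM | 36 µM | all but E at the start; E goes in evenly over 1.60 min, the run ends at 2.0 min | 2.0 min |

- the stated concentrations are those of everything mixed, before any reaction; amounts are the same in each set-up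
- the feed brings no volume worth counting
- run time (east): 2.0 min

- order of the set-ups by the amount of L at the outlet or at the end, in percent of the E put in, highest first (north-east / east / south)
- amount of L at the outlet or at the end, in percent of the E put in, north-east
- amount of L at the outlet or at the end, in percent of the E put in, east
- amount of L at the outlet or at the end, in percent of the E put in, south

Write x for the share of the charged E still free, and a for the share of the charged enzyme still working, Q and E.Q together.

1. Find how E holds the enzyme. Step 1 runs back at 25.6 /s, so E.Q stands to Q as E stands to 1.40 mM, the Michaelis constant. That is 2.80% of the charge. Drop the way back from L, since its constant 8.38 /M/s lies far below 23000 /M/s.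

2. Reckon the ceiling. Enzyme that stayed whole and held E throughout would turn over 61.1% of the charge in 2.0 min. With E still at its full charge in east, 97.3% of it holds E.

3. Divide the rate of loss by the rate of making L. Let Z fall with a, as its charge 36 µM is close to the 38 µM of Q. What remains is n = k3 times Z's charge times Km, over k2 times Q's charge, which is 0.516. Call n the wear exponent, the relative fall of a for each relative fall of x. So in east a = x^n, and each share of L costs a relative n/x.

4. First way, for east: put a = x^n into the rate of E, and hold the share of working enzyme that holds E at its start value. Then x^(1−n) = 1 − (1−n) times the ceiling times the start share, which gives L = 50.4%.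

5. Second way, for east: treat the wear as a correction to the ceiling. Hold the share of working enzyme standing as Q at its start value 2.73%. Over the run Z then meets Q with the measure 0.306, the mean of a is 87.2%, and L = 51.8%.

6. The two ways part by 1.4 percentage points. The second one cheats: x falls to about half, so the share standing as Q ends about twice its start value, while the share that the first way holds moves from 97.3% to 94.7%. Commit to 50.4% for east.

7. Rank the rest by the price n/x, without reckoning their yields. In south x starts at nought, and when it reaches 2.80% the price n/x is 18.4, far above the 0.516 that east pays at its start. So put south below east and, as a judgement, the tank between.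

The forecast gave east > north-east > south, with 42.4% for north-east, 49.9% for east and 30% for south, holding that “Z can only catch free Q, which is scarce when E is high”. Its figure for east lies 0.50 points below my 50.4%.

The simulation gives east > north-east > south, with 42.4% for north-east, 49.9% for east and 29.7% for south.

Take x = 50.0% in east at 2.00 min: a = x^n gives 69.9%, and E.Q with Q reads 70.2%. Now carry n to south read later. Its feed ended at 1.60 min, so from 2.00 min, with x = 70.3% and a = 46.9%, it runs as a closed flask. The first way, started from there in south, gives x = 35.2% at 5.0 min, so L = 64.8%. South read at 5.0 min shows E 35.3% and L 64.7%.

(The rate constants are invented; the rest is arithmetic.)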